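**Retrosynthetic overview**

1. The target is a flavanone (benzo ring A, catechol ring B, pyranone ring C) joined through C5' of ring B to C8 of an apigenin (flavone) unit; it comes from its hepta-O-benzyl ether 15 by hydrogenolysis.
2. Ring C of 15 is cut at O1–C2 and C4–C4a: 3,5-bis(benzyloxy)phenol 13 (ring A carrying O1) plus the (4R)-4-aryl-β-lactone 12, whose three ring carbons become C4, C3 and C2. O1–C2 forms by SN2 with inversion, then the ring closes at carbon by Friedel–Crafts acylation in the same flask.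
3. Enabling feature: ring C is a β-aryloxy ketone, so O1 and the C4 carbonyl sit 1,3 across C2–C3 like the two electrophilic carbons of a β-lactone; ring A is a phloroglucinol in which the two carbons ortho to O1 (C4a and C8) are equivalent and each is activated by three oxygens.
4. Lactone 12 comes from the (R)-β-hydroxy acid 11; the biaryl bond C5'–C8 is made by Suzuki coupling of the ring B boronate with 8-iodo-tri-O-benzylapigenin 3; the (R)-carbinol comes from asymmetric transfer hydrogenation of β-keto ester 7.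
5. Ring order: the flavone rings are bought as apigenin, ring B is attached by the biaryl coupling, the temporary β-lactone ring is closed, and ring C is formed in the penultimate step.

Key step: step 9

Assumption: the C5'–C8 biaryl axis (three ortho oxygen substituents, no descriptor in the target) is taken as configurationally labile, so no axial control is planned.
Abbreviations: Bn = benzyl; Ar = 3,4-bis(benzyloxy)-5-{5,7-bis(benzyloxy)-2-[4-(benzyloxy)phenyl]-4-oxo-4H-chromen-8-yl}phenyl.

Step 1
Reactants: 1 apigenin (5,7-dihydroxy-2-(4-hydroxyphenyl)-4H-chromen-4-one)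
Product: 2 5,7-bis(benzyloxy)-2-[4-(benzyloxy)phenyl]-4H-chromen-4-one
Conditions: BnBr (excess), K2CO3, KI (cat.), DMF, 80 °C
Reagents that add atoms: benzyl bromide, BrCc1ccccc1
Why: Williamson etherification, in which excess halide, iodide catalysis and heat should also alkylate the hydrogen-bonded 5-OH, giving ethers that are removed by hydrogenolysis at the end.

Step 2
Reactants: 2 5,7-bis(benzyloxy)-2-[4-(benzyloxy)phenyl]-4H-chromen-4-one
Product: 3 5,7-bis(benzyloxy)-2-[4-(benzyloxy)phenyl]-8-iodo-4H-chromen-4-one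
Conditions: I2, CF3CO2Ag, CH2Cl2, 0 °C to rt
Reagents that add atoms: iodine, II
Why: Silver-assisted electrophilic aromatic iodination of the dialkoxy benzo ring of the flavone, expected at C8 (flanked by one benzyloxy group and the pyranone oxygen) in preference to C6 between two benzyloxy groups and to the less electron-rich C3 and benzyloxyphenyl positions.

Step 3
Reactants: 4 3-bromo-4,5-dihydroxybenzaldehyde
Product: 5 3,4-bis(benzyloxy)-5-bromobenzaldehyde
Conditions: BnBr, K2CO3, DMF, 60 °C
Reagents that add atoms: benzyl bromide, BrCc1ccccc1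
Why: Williamson etherification of both catechol hydroxyls, which should proceed cleanly because the aldehyde has no enolisable position.

Step 4
Reactants: 5 3,4-bis(benzyloxy)-5-bromobenzaldehyde; 6 ethyl diazoacetate
Product: 7 ethyl 3-[3,4-bis(benzyloxy)-5-bromophenyl]-3-oxopropanoate
Conditions: NbCl5 (5 mol%), CH2Cl2, rt
Reagents that add atoms: none
Why: Roskamp homologation, in which the Lewis-acid-activated aldehyde is attacked by the diazo carbon and a 1,2-hydride shift with loss of dinitrogen should give the β-keto ester.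

Step 5
Reactants: 7 ethyl 3-[3,4-bis(benzyloxy)-5-bromophenyl]-3-oxopropanoate
Product: 8 ethyl (3R)-3-[3,4-bis(benzyloxy)-5-bromophenyl]-3-hydroxypropanoate
Conditions: RuCl(p-cymene)[(R,R)-TsDPEN] (1 mol%), HCO2H/Et3N (5:2), DMF, 40 °C
Reagents that add atoms: none
Why: Noyori asymmetric transfer hydrogenation of an aryl ketone, in which the (R,R)-diamine catalyst should deliver hydride to the face that gives the (R)-benzylic alcohol (the same sense as acetophenone to (R)-1-phenylethanol), leaving the aryl bromide and benzyl ethers untouched.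

Step 6
Reactants: 8 ethyl (3R)-3-[3,4-bis(benzyloxy)-5-bromophenyl]-3-hydroxypropanoate; 3 5,7-bis(benzyloxy)-2-[4-(benzyloxy)phenyl]-8-iodo-4H-chromen-4-one
Product: 10 ethyl (3R)-3-Ar-3-hydroxypropanoate, via pinacol boronate 9 (not isolated)
Conditions: B2pin2, KOAc, Pd(dppf)Cl2 (cat.), 1,4-dioxane, 90 °C; then 3, Pd(OAc)2/SPhos (cat.), aq. K3PO4, 80 °C
Reagents that add atoms: none
Why: Miyaura borylation of the aryl bromide followed in the same flask by Suzuki–Miyaura coupling with the hindered 8-iodoflavone, for which the dialkylbiarylphosphine ligand is chosen to form the tri-ortho-substituted biaryl while the mild phosphate base should spare the ester and the carbinol stereocenter.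

Step 7
Reactants: 10 ethyl (3R)-3-Ar-3-hydroxypropanoate
Product: 11 (3R)-3-Ar-3-hydroxypropanoic acid
Conditions: LiOH, THF/H2O, 0 °C to rt; then aq. HCl to pH 3, 0 °C
Reagents that add atoms: lithium hydroxide, [Li+].[OH-]
Why: Ester saponification at low temperature, which should leave the flavone, the benzyl ethers and the configuration of the β-carbinol unchanged.

Step 8
Reactants: 11 (3R)-3-Ar-3-hydroxypropanoic acid
Product: 12 (4R)-4-Ar-oxetan-2-one
Conditions: PhSO2Cl, pyridine, 0 °C; used cold and without delay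
Reagents that add atoms: none
Why: β-Lactonisation by carboxyl activation (mixed carboxylic–sulfonic anhydride, then 4-exo-trig attack of the hydroxyl on the acyl carbon), so the C–O bond at the stereocenter is never broken and the (R) configuration is retained.

Step 9
Reactants: 12 (4R)-4-Ar-oxetan-2-one; 13 3,5-bis(benzyloxy)phenol
Product: 15 (2S)-2-Ar-5,7-bis(benzyloxy)-2,3-dihydro-4H-chromen-4-one, via caesium carboxylate 14 (not isolated)
Conditions: Cs2CO3, MeCN, 0 °C to rt; then (CF3CO)2O, 0 °C to rt
Reagents that add atoms: none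
Why: Proposed new method: the caesium phenoxide of 13 should open the strained lactone 12 by backside attack at its benzylic ring carbon (alkyl–oxygen cleavage, forming O1–C2) to give carboxylate 14, which (CF3CO)2O converts into a mixed anhydride that acylates the electron-rich aryloxy ring at the carbon ortho to the new ether oxygen (forming C4–C4a). The closest known reaction types are the chromanone synthesis from phenoxides and β-propiolactone followed by cyclodehydration of the 3-aryloxypropanoic acid, and the invertive opening of 4-substituted β-lactones by azide, thiolate and cuprate nucleophiles; what is new is the use of a 4-aryl lactone with a phenoxide and the transfer of its configuration into a flavanone in one flask. Ring C is closed at the C4–C4a carbon–carbon bond by a 6-exo-trig Friedel–Crafts acylation, while O1–C2 is made beforehand by the intermolecular substitution. The stereocenter C2 is controlled by the substrate: inversion turns the (4R)-lactone carbon into the (S)-configured ether carbon, and the acylation does not touch it. The step needs O- over C-alkylation and alkyl–oxygen over acyl–oxygen attack, which the caesium phenoxide in MeCN and the reversibility of acyl attack (the hydroxy aryl ester alkoxide re-closes to the lactone) should secure, and SN2 over ionisation, which is helped by the 4'-benzyloxy group being twisted out of conjugation between its two ortho neighbours and by the basic, aprotic, cold medium. The site of acylation is not an issue, because the two carbons ortho to O1 in 13 are equivalent and each is activated by three oxygens, so that only the 5,7-dioxygenated chromanone can form and acylation of the less activated ring B should not compete.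

Step 10
Reactants: 15 (2S)-2-Ar-5,7-bis(benzyloxy)-2,3-dihydro-4H-chromen-4-one
Product: 16 (2S)-2-{3,4-dihydroxy-5-[5,7-dihydroxy-2-(4-hydroxyphenyl)-4-oxo-4H-chromen-8-yl]phenyl}-5,7-dihydroxy-2,3-dihydro-4H-chromen-4-one
Conditions: H2 (1 atm), Pd/C, THF/MeOH, rt
Reagents that add atoms: none
Why: Catalytic hydrogenolysis of the seven O-benzyl ethers under neutral conditions, which avoids the base-mediated ring opening (retro-oxa-Michael) that would racemise C2, and should be stopped at full debenzylation before the flavone double bond or the benzylic C2–O1 bond is attacked.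

**Compound list**

1 | apigenin | O=c1cc(-c2ccc(O)cc2)oc2cc(O)cc(O)c12 | starting material
2 | 5,7-bis(benzyloxy)-2-[4-(benzyloxy)phenyl]-4H-chromen-4-one | O=c1cc(-c2ccc(OCc3ccccc3)cc2)oc2cc(OCc3ccccc3)cc(OCc3ccccc3)c12 | intermediate
3 | 5,7-bis(benzyloxy)-2-[4-(benzyloxy)phenyl]-8-iodo-4H-chromen-4-one | O=c1cc(-c2ccc(OCc3ccccc3)cc2)oc2c(I)c(OCc3ccccc3)cc(OCc3ccccc3)c12 | intermediate
4 | 3-bromo-4,5-dihydroxybenzaldehyde | O=Cc1cc(O)c(O)c(Br)c1 | starting material
5 | 3,4-bis(benzyloxy)-5-bromobenzaldehyde | O=Cc1cc(OCc2ccccc2)c(OCc2ccccc2)c(Br)c1 | intermediate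
6 | ethyl diazoacetate | CCOC(=O)C=[N+]=[N-] | starting material
7 | ethyl 3-[3,4-bis(benzyloxy)-5-bromophenyl]-3-oxopropanoate | CCOC(=O)CC(=O)c1cc(OCc2ccccc2)c(OCc2ccccc2)c(Br)c1 | intermediate
8 | ethyl (3R)-3-[3,4-bis(benzyloxy)-5-bromophenyl]-3-hydroxypropanoate | CCOC(=O)C[C@@H](O)c1cc(OCc2ccccc2)c(OCc2ccccc2)c(Br)c1 | intermediate
9 | ethyl (3R)-3-[3,4-bis(benzyloxy)-5-(4,4,5,5-tetramethyl-1,3,2-dioxaborolan-2-yl)phenyl]-3-hydroxypropanoate | CCOC(=O)C[C@@H](O)c1cc(OCc2ccccc2)c(OCc2ccccc2)c(B2OC(C)(C)C(C)(C)O2)c1 | intermediate (not isolated)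
10 | ethyl (3R)-3-{3,4-bis(benzyloxy)-5-[5,7-bis(benzyloxy)-2-(4-(benzyloxy)phenyl)-4-oxo-4H-chromen-8-yl]phenyl}-3-hydroxypropanoate | CCOC(=O)C[C@@H](O)c1cc(OCc2ccccc2)c(OCc2ccccc2)c(-c2c(OCc3ccccc3)cc(OCc3ccccc3)c3c(=O)cc(-c4ccc(OCc5ccccc5)cc4)oc23)c1 | intermediate
11 | (3R)-3-{3,4-bis(benzyloxy)-5-[5,7-bis(benzyloxy)-2-(4-(benzyloxy)phenyl)-4-oxo-4H-chromen-8-yl]phenyl}-3-hydroxypropanoic acid | OC(=O)C[C@@H](O)c1cc(OCc2ccccc2)c(OCc2ccccc2)c(-c2c(OCc3ccccc3)cc(OCc3ccccc3)c3c(=O)cc(-c4ccc(OCc5ccccc5)cc4)oc23)c1 | intermediate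
12 | (4R)-4-{3,4-bis(benzyloxy)-5-[5,7-bis(benzyloxy)-2-(4-(benzyloxy)phenyl)-4-oxo-4H-chromen-8-yl]phenyl}oxetan-2-one | O=C1C[C@H](c2cc(OCc3ccccc3)c(OCc3ccccc3)c(-c3c(OCc4ccccc4)cc(OCc4ccccc4)c4c(=O)cc(-c5ccc(OCc6ccccc6)cc5)oc34)c2)O1 | intermediate
13 | 3,5-bis(benzyloxy)phenol | Oc1cc(OCc2ccccc2)cc(OCc2ccccc2)c1 | starting material
14 | caesium (3S)-3-{3,4-bis(benzyloxy)-5-[5,7-bis(benzyloxy)-2-(4-(benzyloxy)phenyl)-4-oxo-4H-chromen-8-yl]phenyl}-3-[3,5-bis(benzyloxy)phenoxy]propanoate | [Cs+].[O-]C(=O)C[C@@H](c1cc(OCc2ccccc2)c(OCc2ccccc2)c(-c2c(OCc3ccccc3)cc(OCc3ccccc3)c3c(=O)cc(-c4ccc(OCc5ccccc5)cc4)oc23)c1)Oc1cc(OCc2ccccc2)cc(OCc2ccccc2)c1 | intermediate (not isolated)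
15 | (2S)-5,7-bis(benzyloxy)-2-{3,4-bis(benzyloxy)-5-[5,7-bis(benzyloxy)-2-(4-(benzyloxy)phenyl)-4-oxo-4H-chromen-8-yl]phenyl}-2,3-dihydro-4H-chromen-4-one | O=C1C[C@@H](c2cc(OCc3ccccc3)c(OCc3ccccc3)c(-c3c(OCc4ccccc4)cc(OCc4ccccc4)c4c(=O)cc(-c5ccc(OCc6ccccc6)cc5)oc34)c2)Oc2cc(OCc3ccccc3)cc(OCc3ccccc3)c21 | intermediate
16 | (2S)-2-{3,4-dihydroxy-5-[5,7-dihydroxy-2-(4-hydroxyphenyl)-4-oxo-4H-chromen-8-yl]phenyl}-5,7-dihydroxy-2,3-dihydro-4H-chromen-4-one | O=C1C[C@@H](c2cc(O)c(O)c(-c3c(O)cc(O)c4c(=O)cc(-c5ccc(O)cc5)oc34)c2)Oc2cc(O)cc(O)c21 | target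

**Step count and risks**

Total step count: 10. Longest linear sequence: 8 steps (4 → 5 → 7 → 8 → 10 → 11 → 12 → 15 → 16; the apigenin branch 1 → 2 → 3 joins at step 6).

Steps most likely to fail:

Step 9 (bears the label "Proposed new method:"). The configuration at C2 may be lost through ionisation of the benzylic C–O bond of 12, or through elimination and re-addition at the mixed-anhydride stage. The phenoxide may also be diverted to carbon alkylation or to attack at the acyl carbon. The fallback uses known chemistry and sets out from 10. Mitsunobu etherification of the (R)-carbinol with phenol 13 (PPh3, DIAD, toluene, 0 °C, inversion at the benzylic carbon) should give ethyl (3S)-3-Ar-3-[3,5-bis(benzyloxy)phenoxy]propanoate F1. Saponification (LiOH, THF/H2O, 0 °C) should give (3S)-3-Ar-3-[3,5-bis(benzyloxy)phenoxy]propanoic acid F2. Intramolecular Friedel–Crafts acylation of F2 with (CF3CO)2O in CH2Cl2 at 0 °C should close ring C, and the sequence comes back to the route at 15.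

Step 8. The benzylic hydroxyl may be activated in place of the carboxyl group, and the electron-rich β-aryl system may fragment by decarboxylation to the styrene during ring closure. The fallback sets out from 5 and 3 and builds the lactone by cycloaddition, so that the benzylic C–O bond is never activated. One-flask Miyaura borylation of 5 (B2pin2, KOAc, Pd(dppf)Cl2) should give 3,4-bis(benzyloxy)-5-(4,4,5,5-tetramethyl-1,3,2-dioxaborolan-2-yl)benzaldehyde F3, which is coupled without isolation with 3 (Pd(OAc)2/SPhos, aq. K3PO4) to give the biaryl aldehyde Ar-CHO F4. A catalytic asymmetric ketene–aldehyde [2+2] cycloaddition (acetyl chloride, iPr2NEt, O-trimethylsilylquinine (cat.), LiClO4, CH2Cl2/Et2O, −78 °C) should then give the lactone, and the sequence comes back to the route at 12. The alkaloid pseudoenantiomer is to be chosen so that the lactone correlates with 11 after ring opening.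

Step 4. With the electron-rich aryl group, 1,2-aryl migration may compete with the wanted 1,2-hydride shift, and addition of the diazo ester to the aromatic aldehyde may be slow. The fallback sets out from 5. Aldol addition of the lithium enolate of ethyl acetate (LDA, EtOAc, THF, −78 °C) should give racemic ethyl 3-[3,4-bis(benzyloxy)-5-bromophenyl]-3-hydroxypropanoate F5. Dess–Martin oxidation of F5 should give the β-keto ester, and the sequence comes back to the route at 7.

**Further compounds**

F1 | step 9 | ethyl (3S)-3-{3,4-bis(benzyloxy)-5-[5,7-bis(benzyloxy)-2-(4-(benzyloxy)phenyl)-4-oxo-4H-chromen-8-yl]phenyl}-3-[3,5-bis(benzyloxy)phenoxy]propanoate | CCOC(=O)C[C@@H](c1cc(OCc2ccccc2)c(OCc2ccccc2)c(-c2c(OCc3ccccc3)cc(OCc3ccccc3)c3c(=O)cc(-c4ccc(OCc5ccccc5)cc4)oc23)c1)Oc1cc(OCc2ccccc2)cc(OCc2ccccc2)c1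
F2 | step 9 | (3S)-3-{3,4-bis(benzyloxy)-5-[5,7-bis(benzyloxy)-2-(4-(benzyloxy)phenyl)-4-oxo-4H-chromen-8-yl]phenyl}-3-[3,5-bis(benzyloxy)phenoxy]propanoic acid | OC(=O)C[C@@H](c1cc(OCc2ccccc2)c(OCc2ccccc2)c(-c2c(OCc3ccccc3)cc(OCc3ccccc3)c3c(=O)cc(-c4ccc(OCc5ccccc5)cc4)oc23)c1)Oc1cc(OCc2ccccc2)cc(OCc2ccccc2)c1
F3 | step 8 | 3,4-bis(benzyloxy)-5-(4,4,5,5-tetramethyl-1,3,2-dioxaborolan-2-yl)benzaldehyde | O=Cc1cc(OCc2ccccc2)c(OCc2ccccc2)c(B2OC(C)(C)C(C)(C)O2)c1
F4 | step 8 | 3,4-bis(benzyloxy)-5-{5,7-bis(benzyloxy)-2-[4-(benzyloxy)phenyl]-4-oxo-4H-chromen-8-yl}benzaldehyde | O=Cc1cc(OCc2ccccc2)c(OCc2ccccc2)c(-c2c(OCc3ccccc3)cc(OCc3ccccc3)c3c(=O)cc(-c4ccc(OCc5ccccc5)cc4)oc23)c1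
F5 | step 4 | racemic ethyl 3-[3,4-bis(benzyloxy)-5-bromophenyl]-3-hydroxypropanoate | CCOC(=O)CC(O)c1cc(OCc2ccccc2)c(OCc2ccccc2)c(Br)c1
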